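**Retrosynthetic overview**
1. The senecioate C–O bond is cut last (Steglich esterification after desilylation), which leaves the (R)-carbinol quinone 23/22.
2. Key disconnection: the quinone C3–C4 bond (vinyl CH to the carbonyl peri to the C5 hydroxyl), leading back to 2-ethynyl-2-hydroxybenzocyclobutenone 19. The enabling feature is the strained cyclobutenone ring fused to the benzene ring (C1 carbonyl, C2 carbinol, C2a, C6a), with OH and ethynyl both on C2 and the C1 carbonyl on the ring carbon beside the phenol carbon C6.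
3. 19 comes from phenoxide-directed acetylide addition to hydroxy dione 17, and 17 from aryne [2+2] cycloaddition of bromide 10 with tris(trimethylsilyloxy)ethene, oxidation and MOM removal.
4. The side chain comes from Brown allylboration of aldehyde 4 (sets the R centre) and cross-metathesis to the prenyl group; the arene comes from 2,5-dihydroxybenzaldehyde.
5. Ring order: benzene ring (purchased), then the four-membered ring (step 7), then the quinone ring by ring expansion of the four-membered ring (step 11).

Key step: step 11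

Assumption: the stereodescriptor in the target corresponds to the (R) configuration at the side-chain carbinol carbon (shikonin series); all intermediates are drawn accordingly.
Remark: four-membered-ring compounds are named on the benzocyclobutene skeleton (C1 and C2 in the small ring, C2a, C3 to C6, C6a). TBSO = tert-butyldimethylsilyloxy, MOM = methoxymethyl. Compound 14 is expected together with its regioisomer (carbonyl and carbinol exchanged) and carbinol epimers; all of them give 15 in step 8. Starting materials 1, 5, 8, 11, 18, 24 and the unnumbered reagents are catalogue chemicals.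

**Step 1**
Reactants: 1 2,5-dihydroxybenzaldehyde
Product: 2 2-hydroxy-5-(methoxymethoxy)benzaldehyde
Conditions: MOMCl (1.05 equiv), iPr2NEt, CH2Cl2, 0 °C
Reagents that add atoms: chloromethyl methyl ether, COCCl
Why: O-alkylation (MOM protection) should occur at the C5 hydroxyl, because the C2 hydroxyl is held in a hydrogen bond to the formyl group and is the poorer nucleophile.

**Step 2**
Reactants: 2 2-hydroxy-5-(methoxymethoxy)benzaldehyde
Product: 3 3-bromo-2-hydroxy-5-(methoxymethoxy)benzaldehyde
Conditions: NBS, MeCN, 0 °C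
Reagents that add atoms: N-bromosuccinimide, O=C1CCC(=O)N1Br
Why: Electrophilic aromatic bromination should go to C3, the only position ortho to the free phenol (para is blocked) and meta to the deactivating formyl group.

**Step 3**
Reactants: 3 3-bromo-2-hydroxy-5-(methoxymethoxy)benzaldehyde
Product: 4 3-bromo-2-methoxy-5-(methoxymethoxy)benzaldehyde
Conditions: MeI, K2CO3, DMF, rt
Reagents that add atoms: iodomethane, CI
Why: Williamson ether synthesis on the only free phenol fixes the methoxy group that the target keeps.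

**Step 4**
Reactants: 4 3-bromo-2-methoxy-5-(methoxymethoxy)benzaldehyde; 5 (+)-B-allyldiisopinocampheylborane
Product: 7 (1R)-1-[3-bromo-2-methoxy-5-(methoxymethoxy)phenyl]but-3-en-1-ol, via borinate ester 6 (not isolated)
Conditions: 5 (1 M in pentane), Et2O, −78 °C; then NaOH, H2O2, 0 °C → rt
Reagents that add atoms: none
Why: Brown asymmetric allylboration through a closed chair transition state; the reagent of the (−)-α-pinene series should deliver allyl to the Re face of the aryl aldehyde and so set the (R) carbinol centre (the antipodal reagent is the one known to give (S) alcohols from aryl aldehydes).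

**Step 5**
Reactants: 7 (1R)-1-[3-bromo-2-methoxy-5-(methoxymethoxy)phenyl]but-3-en-1-ol; 8 2-methylbut-2-ene
Product: 9 (1R)-1-[3-bromo-2-methoxy-5-(methoxymethoxy)phenyl]-4-methylpent-3-en-1-ol
Conditions: second-generation Grubbs catalyst (H2IMes)(PCy3)Cl2Ru=CHPh (5 mol %), 8 (excess)/CH2Cl2, 40 °C
Reagents that add atoms: none
Why: Olefin cross-metathesis of the terminal alkene with excess trisubstituted alkene converts allyl into prenyl with loss of propene and does not touch the stereocentre.

**Step 6**
Reactants: 9 (1R)-1-[3-bromo-2-methoxy-5-(methoxymethoxy)phenyl]-4-methylpent-3-en-1-ol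
Product: 10 TBS ether of 9
Conditions: TBSCl, imidazole, DMF, rt
Reagents that add atoms: tert-butyldimethylsilyl chloride, CC(C)(C)[Si](C)(C)Cl
Why: Silylation of the secondary alcohol protects it against the amide base of step 7 and the oxidant of step 8.

**Step 7**
Reactants: 10 TBS ether of 9; 11 tris(trimethylsilyloxy)ethene
Product: 14 1-hydroxy-3-methoxy-6-(methoxymethoxy)-4-[(1R)-1-(TBSO)-4-methylpent-3-en-1-yl]benzocyclobuten-2(1H)-one, via aryne 12 (not isolated), via tris(trimethylsilyloxy) cycloadduct 13 (not isolated)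
Conditions: LiTMP (from 2,2,6,6-tetramethylpiperidine and n-BuLi, 2.5 equiv), 11 (3 equiv), THF, −78 → 0 °C; then 0.5 M HCl, THF, 0 °C
Reagents that add atoms: none
Why: LiTMP should remove the proton flanked by bromine and the MOM ether and expel LiBr to give aryne 12, which undergoes the stepwise [2+2] cycloaddition known for arynes and ketene silyl acetals to give 13; dilute acid then frees the ketone and the carbinol while the MOM and TBS ethers stay.

**Step 8**
Reactants: 14 hydroxy ketone (isomer mixture)
Product: 15 3-methoxy-6-(methoxymethoxy)-4-[(1R)-1-(TBSO)-4-methylpent-3-en-1-yl]benzocyclobutene-1,2-dione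
Conditions: Dess–Martin periodinane, CH2Cl2, 0 °C → rt
Reagents that add atoms: none
Why: Dess–Martin oxidation of the α-hydroxy ketone to the 1,2-dione, in which all regioisomers and epimers of 14 converge on one compound.

**Step 9**
Reactants: 15 MOM-protected dione
Product: 17 6-hydroxy-3-methoxy-4-[(1R)-1-(TBSO)-4-methylpent-3-en-1-yl]benzocyclobutene-1,2-dione, via aryl trimethylsilyl ether 16 (not isolated)
Conditions: TMSOTf, 2,2′-bipyridyl, CH2Cl2, 0 °C; then H2O
Reagents that add atoms: none
Why: Silyl triflate buffered by 2,2′-bipyridyl converts aromatic MOM ethers into aryl silyl ethers under non-protic conditions that should spare the benzylic TBS ether, the prenyl alkene and the dione, and water then hydrolyses the labile aryl TMS ether to the phenol.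

**Step 10**
Reactants: 17 hydroxy dione; 18 ethynylmagnesium bromide
Product: 19 2-ethynyl-2,6-dihydroxy-3-methoxy-4-[(1R)-1-(TBSO)-4-methylpent-3-en-1-yl]benzocyclobuten-1(2H)-one
Conditions: HC≡CMgBr (3 equiv, 0.5 M in THF), THF, −78 → −40 °C; sat. aq NH4Cl
Reagents that add atoms: none
Why: Acetylide 1,2-addition to a benzocyclobutenedione; the first equivalent forms the magnesium phenoxide, whose donation into the C1 carbonyl (vinylogous carboxylate) deactivates it, so the nucleophile should add to the C2 carbonyl, whose neighbouring methoxy group is twisted out of conjugation by the side chain (the new carbinol centre forms as both epimers, which does not matter).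

**Step 11**
Reactants: 19 ethynyl carbinol
Product: 22 5-hydroxy-8-methoxy-7-[(1R)-1-(TBSO)-4-methylpent-3-en-1-yl]naphthalene-1,4-dione, via quinoid vinylketene 20 (not isolated), via diradical 21 (not isolated)
Conditions: degassed p-xylene (0.01 M), 135 °C
Reagents that add atoms: none
Why: Heating opens the cyclobutenone by conrotatory 4π electrocyclic cleavage of the C1–C2 bond, and the C2 hydroxyl rotates outward (donor torquoselectivity), which places the ethynyl group next to the ketene in o-quinoid vinylketene 20. The ketene carbon (former C1, attached to the ring carbon beside the phenol) then bonds to the terminal alkyne carbon to give the aromatic σ,π-diradical 21, and transfer of the carbinol hydrogen to the aryl radical centre delivers quinone 22 without any oxidant. The closest known reaction is the Moore rearrangement of 4-alkynyl-4-hydroxycyclobutenones to quinones, in its benzo-fused form that turns acetylide adducts of benzocyclobutenediones into 1,4-naphthoquinones. The six-membered quinone ring closes in a 6-endo-dig mode; the 5-exo-dig alternative would leave an unstabilised primary vinyl radical because the alkyne is terminal, and closure is driven by the return of benzene aromaticity and the release of four-membered-ring strain. No stereocentre is created: the carbinol centre of 19 is destroyed, so both epimers converge, and the remote (R) silyloxy centre is not touched. The regiochemistry (which carbonyl ends up peri to the hydroxyl) is fixed by the constitution of 19, and high dilution in a non-nucleophilic solvent should keep the free phenol from intercepting the ketene.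

**Step 12**
Reactants: 22 silyl-protected quinone
Product: 23 5-hydroxy-7-[(1R)-1-hydroxy-4-methylpent-3-en-1-yl]-8-methoxynaphthalene-1,4-dione
Conditions: HF·pyridine, pyridine, THF, 0 °C → rt
Reagents that add atoms: none
Why: Fluoride cleavage of the secondary silyl ether under pyridine-buffered conditions, which should avoid acid-induced cyclisation of the freed carbinol onto the prenyl alkene and leave the quinone untouched.

**Step 13**
Reactants: 23 quinone alcohol; 24 3-methylbut-2-enoic acid
Product: 25 (1R)-1-(4-hydroxy-1-methoxy-5,8-dioxo-5,8-dihydronaphthalen-2-yl)-4-methylpent-3-en-1-yl 3-methylbut-2-enoate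
Conditions: DCC, DMAP (cat.), CH2Cl2, 0 °C → rt
Reagents that add atoms: none
Why: Steglich esterification acylates the secondary alcohol while the peri hydroxyl, locked in a hydrogen bond to the C4 carbonyl, is a poor nucleophile; no bond to the stereocentre is broken, so the (R) configuration is retained.

**Compound list**
1 | 2,5-dihydroxybenzaldehyde | O=Cc1cc(O)ccc1O | starting material
2 | 2-hydroxy-5-(methoxymethoxy)benzaldehyde | O=Cc1cc(OCOC)ccc1O | intermediate
3 | 3-bromo-2-hydroxy-5-(methoxymethoxy)benzaldehyde | O=Cc1cc(OCOC)cc(Br)c1O | intermediate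
4 | 3-bromo-2-methoxy-5-(methoxymethoxy)benzaldehyde | COc1c(C=O)cc(OCOC)cc1Br | intermediate
5 | (+)-B-allyldiisopinocampheylborane, (+)-Ipc2B(allyl), isopinocampheyl groups from (1S,5S)-(−)-α-pinene | C=CCB([C@H]1C[C@H]2C[C@@H]([C@@H]1C)C2(C)C)[C@H]1C[C@H]2C[C@@H]([C@@H]1C)C2(C)C | starting material
6 | (1R)-1-[3-bromo-2-methoxy-5-(methoxymethoxy)phenyl]but-3-en-1-yl diisopinocampheylborinate (not isolated) | COc1c([C@@H](CC=C)OB([C@H]2C[C@H]3C[C@@H]([C@@H]2C)C3(C)C)[C@H]2C[C@H]3C[C@@H]([C@@H]2C)C3(C)C)cc(OCOC)cc1Br | intermediate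
7 | (1R)-1-[3-bromo-2-methoxy-5-(methoxymethoxy)phenyl]but-3-en-1-ol | COc1c([C@@H](CC=C)O)cc(OCOC)cc1Br | intermediate
8 | 2-methylbut-2-ene | CC=C(C)C | starting material
9 | (1R)-1-[3-bromo-2-methoxy-5-(methoxymethoxy)phenyl]-4-methylpent-3-en-1-ol | COc1c([C@@H](CC=C(C)C)O)cc(OCOC)cc1Br | intermediate
10 | {[(1R)-1-[3-bromo-2-methoxy-5-(methoxymethoxy)phenyl]-4-methylpent-3-en-1-yl]oxy}(tert-butyl)dimethylsilane | COc1c([C@@H](CC=C(C)C)O[Si](C)(C)C(C)(C)C)cc(OCOC)cc1Br | intermediate
11 | tris(trimethylsilyloxy)ethene | C[Si](C)(C)OC=C(O[Si](C)(C)C)O[Si](C)(C)C | starting material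
12 | 3-methoxy-6-(methoxymethoxy)-4-[(1R)-1-(tert-butyldimethylsilyloxy)-4-methylpent-3-en-1-yl]-1,2-didehydrobenzene (aryne, not isolated) | COC1=C([C@@H](CC=C(C)C)O[Si](C)(C)C(C)(C)C)C=C(OCOC)C#C1 | intermediate
13 | 3-methoxy-6-(methoxymethoxy)-4-[(1R)-1-(tert-butyldimethylsilyloxy)-4-methylpent-3-en-1-yl]-1,2,2-tris(trimethylsilyloxy)-1,2-dihydrobenzocyclobutene (not isolated; drawn as one regioisomer, C1 epimers) | COc1c([C@@H](CC=C(C)C)O[Si](C)(C)C(C)(C)C)cc(OCOC)c2c1C(O[Si](C)(C)C)(O[Si](C)(C)C)C2O[Si](C)(C)C | intermediate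
14 | 1-hydroxy-3-methoxy-6-(methoxymethoxy)-4-[(1R)-1-(tert-butyldimethylsilyloxy)-4-methylpent-3-en-1-yl]benzocyclobuten-2(1H)-one (C1 epimers; the regioisomer with carbonyl and carbinol exchanged is expected alongside) | COc1c([C@@H](CC=C(C)C)O[Si](C)(C)C(C)(C)C)cc(OCOC)c2c1C(=O)C2O | intermediate
15 | 3-methoxy-6-(methoxymethoxy)-4-[(1R)-1-(tert-butyldimethylsilyloxy)-4-methylpent-3-en-1-yl]benzocyclobutene-1,2-dione | COc1c([C@@H](CC=C(C)C)O[Si](C)(C)C(C)(C)C)cc(OCOC)c2c1C(=O)C2=O | intermediate
16 | 3-methoxy-6-(trimethylsilyloxy)-4-[(1R)-1-(tert-butyldimethylsilyloxy)-4-methylpent-3-en-1-yl]benzocyclobutene-1,2-dione (not isolated) | COc1c([C@@H](CC=C(C)C)O[Si](C)(C)C(C)(C)C)cc(O[Si](C)(C)C)c2c1C(=O)C2=O | intermediate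
17 | 6-hydroxy-3-methoxy-4-[(1R)-1-(tert-butyldimethylsilyloxy)-4-methylpent-3-en-1-yl]benzocyclobutene-1,2-dione | COc1c([C@@H](CC=C(C)C)O[Si](C)(C)C(C)(C)C)cc(O)c2c1C(=O)C2=O | intermediate
18 | ethynylmagnesium bromide | C#C[Mg]Br | starting material
19 | 2-ethynyl-2,6-dihydroxy-3-methoxy-4-[(1R)-1-(tert-butyldimethylsilyloxy)-4-methylpent-3-en-1-yl]benzocyclobuten-1(2H)-one (both C2 epimers) | COc1c([C@@H](CC=C(C)C)O[Si](C)(C)C(C)(C)C)cc(O)c2c1C(O)(C#C)C2=O | intermediate
20 | {2-hydroxy-6-(1-hydroxyprop-2-yn-1-ylidene)-5-methoxy-4-[(1R)-1-(tert-butyldimethylsilyloxy)-4-methylpent-3-en-1-yl]cyclohexa-2,4-dien-1-ylidene}methanone, enol hydroxyl anti and ethynyl syn to the ketene (not isolated) | O/C(C#C)=C1\C(OC)=C([C@@H](CC=C(C)C)O[Si](C)(C)C(C)(C)C)C=C(O)C1=C=O | intermediate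
21 | 2-yl-4-oxyl diradical of 1,5-dihydroxy-8-methoxy-7-[(1R)-1-(tert-butyldimethylsilyloxy)-4-methylpent-3-en-1-yl]naphthalene (not isolated) | COc1c([C@@H](CC=C(C)C)O[Si](C)(C)C(C)(C)C)cc(O)c2c([O])c[c]c(O)c12 | intermediate
22 | 5-hydroxy-8-methoxy-7-[(1R)-1-(tert-butyldimethylsilyloxy)-4-methylpent-3-en-1-yl]naphthalene-1,4-dione | COc1c([C@@H](CC=C(C)C)O[Si](C)(C)C(C)(C)C)cc(O)c2c1C(=O)C=CC2=O | intermediate
23 | 5-hydroxy-7-[(1R)-1-hydroxy-4-methylpent-3-en-1-yl]-8-methoxynaphthalene-1,4-dione | COc1c([C@@H](CC=C(C)C)O)cc(O)c2c1C(=O)C=CC2=O | intermediate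
24 | 3-methylbut-2-enoic acid | CC(C)=CC(=O)O | starting material
25 | (1R)-1-(4-hydroxy-1-methoxy-5,8-dioxo-5,8-dihydronaphthalen-2-yl)-4-methylpent-3-en-1-yl 3-methylbut-2-enoate | COc1c([C@@H](CC=C(C)C)OC(=O)C=C(C)C)cc(O)c2c1C(=O)C=CC2=O | target

**Totals**
Total step count: 13. Longest linear sequence: 13 steps (1 to 25).

**Steps most likely to fail, with fallbacks**

Step 7. The aryne may be consumed by addition of the amide base or by silyl transfer from the ketene acetal instead of [2+2] cycloaddition. The four-membered ring would then be closed reductively and not by cycloaddition. Setting out from 10, bromine–lithium exchange (n-BuLi, THF, −78 °C) and DMF should give 2-methoxy-5-(methoxymethoxy)-3-[(1R)-1-(TBSO)-4-methylpent-3-en-1-yl]benzaldehyde F1. In situ masking of the formyl group with lithium N,N,N′-trimethylethylenediamide, ortho-lithiation (n-BuLi) at the position flanked by the masked formyl group and the MOM ether, and DMF should give the phthalaldehyde F2. Intramolecular pinacol coupling with SmI2 (THF, −78 °C → rt) should give the benzocyclobutene-1,2-diol F3 as a diastereomer mixture. Swern oxidation ((COCl)2, DMSO, Et3N, −78 °C) comes back to the route at dione 15.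

Step 10. The acetylide may attack the other carbonyl, or the base may cleave the four-membered ring of the phenoxide. The ethynyl carbinol would then be set before the second carbonyl exists. Setting out from 14 (the regioisomer in the list, separated by chromatography), ethynylmagnesium bromide (THF, −78 °C) adds to the only ketone to give the ethynyl diol F4. Oxidation of the remaining secondary benzylic alcohol (SO3·pyridine, DMSO, iPr2NEt, 0 °C) gives the MOM-protected ethynyl hydroxy ketone F5, whose carbonyl is by construction the one beside the MOM-ether carbon. Thermolysis as in step 11 passes through the vinylketene F6 and the diradical F7 to the MOM-protected quinone F8. Cleavage of the peri MOM ether (MgBr2·OEt2, Et2O–CH2Cl2, rt, then water) comes back to the route at 22.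

Step 11. The ketene may be intercepted, the ring may close in the five-membered mode, or the diradical may oligomerise. The same bond would then be made by a closed-shell electrocyclisation followed by oxidation. Setting out from 17, vinylmagnesium bromide (THF, −78 °C) gives the vinyl carbinol F9. Heating (toluene, 100 °C) opens it to the dienylketene F10, and 6π electrocyclisation gives the 4-hydroxy-2H-naphthalen-1-one F11, which tautomerises to the naphthalene-1,4,5-triol F12. Oxidation with Ag2O (Et2O, rt) comes back to the route at 22.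

**Further compounds**
F1 | step 7 | 2-methoxy-5-(methoxymethoxy)-3-[(1R)-1-(tert-butyldimethylsilyloxy)-4-methylpent-3-en-1-yl]benzaldehyde | COc1c([C@@H](CC=C(C)C)O[Si](C)(C)C(C)(C)C)cc(OCOC)cc1C=O
F2 | step 7 | 3-methoxy-6-(methoxymethoxy)-4-[(1R)-1-(tert-butyldimethylsilyloxy)-4-methylpent-3-en-1-yl]benzene-1,2-dicarbaldehyde | COc1c([C@@H](CC=C(C)C)O[Si](C)(C)C(C)(C)C)cc(OCOC)c(C=O)c1C=O
F3 | step 7 | 3-methoxy-6-(methoxymethoxy)-4-[(1R)-1-(tert-butyldimethylsilyloxy)-4-methylpent-3-en-1-yl]-1,2-dihydrobenzocyclobutene-1,2-diol (diol diastereomers) | COc1c([C@@H](CC=C(C)C)O[Si](C)(C)C(C)(C)C)cc(OCOC)c2c1C(O)C2O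
F4 | step 10 | 2-ethynyl-3-methoxy-6-(methoxymethoxy)-4-[(1R)-1-(tert-butyldimethylsilyloxy)-4-methylpent-3-en-1-yl]-1,2-dihydrobenzocyclobutene-1,2-diol (diastereomers) | COc1c([C@@H](CC=C(C)C)O[Si](C)(C)C(C)(C)C)cc(OCOC)c2c1C(O)(C#C)C2O
F5 | step 10 | 2-ethynyl-2-hydroxy-3-methoxy-6-(methoxymethoxy)-4-[(1R)-1-(tert-butyldimethylsilyloxy)-4-methylpent-3-en-1-yl]benzocyclobuten-1(2H)-one (C2 epimers) | COc1c([C@@H](CC=C(C)C)O[Si](C)(C)C(C)(C)C)cc(OCOC)c2c1C(O)(C#C)C2=O
F6 | step 10 | {6-(1-hydroxyprop-2-yn-1-ylidene)-5-methoxy-2-(methoxymethoxy)-4-[(1R)-1-(tert-butyldimethylsilyloxy)-4-methylpent-3-en-1-yl]cyclohexa-2,4-dien-1-ylidene}methanone | O/C(C#C)=C1\C(OC)=C([C@@H](CC=C(C)C)O[Si](C)(C)C(C)(C)C)C=C(OCOC)C1=C=O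
F7 | step 10 | 2-yl-4-oxyl diradical of 1-hydroxy-8-methoxy-5-(methoxymethoxy)-7-[(1R)-1-(tert-butyldimethylsilyloxy)-4-methylpent-3-en-1-yl]naphthalene | COc1c([C@@H](CC=C(C)C)O[Si](C)(C)C(C)(C)C)cc(OCOC)c2c([O])c[c]c(O)c12
F8 | step 10 | 8-methoxy-5-(methoxymethoxy)-7-[(1R)-1-(tert-butyldimethylsilyloxy)-4-methylpent-3-en-1-yl]naphthalene-1,4-dione | COc1c([C@@H](CC=C(C)C)O[Si](C)(C)C(C)(C)C)cc(OCOC)c2c1C(=O)C=CC2=O
F9 | step 11 | 2-ethenyl-2,6-dihydroxy-3-methoxy-4-[(1R)-1-(tert-butyldimethylsilyloxy)-4-methylpent-3-en-1-yl]benzocyclobuten-1(2H)-one (C2 epimers) | COc1c([C@@H](CC=C(C)C)O[Si](C)(C)C(C)(C)C)cc(O)c2c1C(O)(C=C)C2=O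
F10 | step 11 | {2-hydroxy-6-(1-hydroxyprop-2-en-1-ylidene)-5-methoxy-4-[(1R)-1-(tert-butyldimethylsilyloxy)-4-methylpent-3-en-1-yl]cyclohexa-2,4-dien-1-ylidene}methanone | O/C(C=C)=C1\C(OC)=C([C@@H](CC=C(C)C)O[Si](C)(C)C(C)(C)C)C=C(O)C1=C=O
F11 | step 11 | 4,8-dihydroxy-5-methoxy-6-[(1R)-1-(tert-butyldimethylsilyloxy)-4-methylpent-3-en-1-yl]naphthalen-1(2H)-one | COc1c([C@@H](CC=C(C)C)O[Si](C)(C)C(C)(C)C)cc(O)c2c1C(O)=CCC2=O
F12 | step 11 | 8-methoxy-7-[(1R)-1-(tert-butyldimethylsilyloxy)-4-methylpent-3-en-1-yl]naphthalene-1,4,5-triol | COc1c([C@@H](CC=C(C)C)O[Si](C)(C)C(C)(C)C)cc(O)c2c(O)ccc(O)c12
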